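**Plan**
- The target is a 3',6''-linked biflavone: a 5-hydroxy-7-methoxyflavone unit (rings A, C, B) and an apigenin unit (rings D, F, E). It has no stereocentre, and the C3'–C6'' axis is not configurationally defined.
- Retrosynthetic cuts, in order: the five O–benzyl bonds; C2–C1' (ring C to ring B); C3'–C6'' (ring B to ring D); then O1–C2 and C2–C3 of ring C, back to an acetophenone and a one-carbon unit.
- Enabling feature: C2–H of ring C is the most acidic C–H of a chromone (vinylic carbon bonded to O1 and β to C4=O), so the intact, already O7-methylated chromone can be zincated and arylated directly. C1' lies para to O4' and meta to C3', a pattern supplied by a commercial 5-chloro-2-(benzyloxy)phenylboronic acid.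
- This cut places the only O-methyl group in a small fragment and all other oxygens in the apigenin half, so no methylation has to discriminate among six phenols.
- Forward order: ring C is closed on the acetophenone; apigenin is dibenzylated, iodinated at C6'', benzylated and coupled to ring B (Suzuki–Miyaura); the two halves are joined by C2–H zincation and Negishi coupling; one hydrogenolysis frees the phenols.
- Stereochemistry: none to set.

Key step: step 7

Remark: unprimed and primed locants refer to the 7-methoxyflavone unit, doubly and triply primed locants to the apigenin unit; compounds 1, 5 and 9 and all reagents are assumed to be commercial.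

**Step 1**
Reactants: 1 1-(2,6-dihydroxy-4-methoxyphenyl)ethan-1-one
Product: 2 1-[2-(benzyloxy)-6-hydroxy-4-methoxyphenyl]ethan-1-one
Conditions: BnBr (1 equiv), K2CO3, acetone, reflux
Reagents that add atoms: benzyl bromide, BrCc1ccccc1
Why: Williamson ether synthesis; the two hydroxyls of 1 are equivalent, and after the first benzylation the remaining one is held in a hydrogen bond to the acetyl oxygen, so the monoether should dominate with one equivalent of bromide.

**Step 2**
Reactants: 2 1-[2-(benzyloxy)-6-hydroxy-4-methoxyphenyl]ethan-1-one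
Product: 4 5-(benzyloxy)-7-methoxy-4H-chromen-4-one, via enaminone 3 (not isolated)
Conditions: Me2NCH(OMe)2, toluene, 100 °C; then concd HCl, CH2Cl2, 40 °C
Reagents that add atoms: N,N-dimethylformamide dimethyl acetal, COC(OC)N(C)C
Why: Enaminone formation at the acetyl methyl group, then acid-promoted oxa-Michael addition of the free phenol and loss of dimethylamine (6-endo closure of ring C), is the standard one-carbon chromone annulation, and aryl benzyl and methyl ethers tolerate the brief acid treatment.

**Step 3**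
Reactants: 5 apigenin
Product: 6 7-(benzyloxy)-2-[4-(benzyloxy)phenyl]-5-hydroxy-4H-chromen-4-one
Conditions: BnBr (2.2 equiv), K2CO3, DMF, rt to 50 °C
Reagents that add atoms: benzyl bromide, BrCc1ccccc1
Why: Williamson ether synthesis; the 7''- and 4'''-hydroxyls are the acidic, unhindered phenols, whereas the 5''-hydroxyl is tied up by the hydrogen bond to C4''=O and should stay free.

**Step 4**
Reactants: 6 7-(benzyloxy)-2-[4-(benzyloxy)phenyl]-5-hydroxy-4H-chromen-4-one
Product: 7 7-(benzyloxy)-2-[4-(benzyloxy)phenyl]-5-hydroxy-6-iodo-4H-chromen-4-one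
Conditions: BnMe3N+ ICl2− (1.1 equiv), CaCO3, CH2Cl2–MeOH, rt
Reagents that add atoms: benzyltrimethylammonium dichloroiodate, C[N+](C)(C)Cc1ccccc1.Cl[I-]Cl
Why: Electrophilic aromatic iodination; the free, chelated 5''-hydroxyl is the strongest donor of ring D and, through bond fixation in its hydrogen-bonded ring, should direct the mild iodinating agent to its ortho carbon C6'' and not to C8''.

**Step 5**
Reactants: 7 7-(benzyloxy)-2-[4-(benzyloxy)phenyl]-5-hydroxy-6-iodo-4H-chromen-4-one
Product: 8 5,7-bis(benzyloxy)-2-[4-(benzyloxy)phenyl]-6-iodo-4H-chromen-4-one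
Conditions: BnBr, K2CO3, DMF, 70 °C
Reagents that add atoms: benzyl bromide, BrCc1ccccc1
Why: Williamson ether synthesis under more forcing conditions overcomes the hydrogen bond of the 5''-hydroxyl and removes the last acidic proton, which the organozinc of step 7 would not tolerate.

**Step 6**
Reactants: 8 5,7-bis(benzyloxy)-2-[4-(benzyloxy)phenyl]-6-iodo-4H-chromen-4-one; 9 [2-(benzyloxy)-5-chlorophenyl]boronic acid
Product: 10 5,7-bis(benzyloxy)-6-[2-(benzyloxy)-5-chlorophenyl]-2-[4-(benzyloxy)phenyl]-4H-chromen-4-one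
Conditions: Pd(PPh3)4 (cat.), K3PO4, DMF–H2O, 90 °C
Reagents that add atoms: none
Why: Suzuki–Miyaura coupling; zerovalent palladium with triphenylphosphine should insert into the C–I bond but not into the electron-rich C–Cl bond, and this catalyst class is precedented for di-ortho-alkoxy aryl iodides with ortho-alkoxy arylboron partners.

**Step 7**
Reactants: 4 5-(benzyloxy)-7-methoxy-4H-chromen-4-one; 10 5,7-bis(benzyloxy)-6-[2-(benzyloxy)-5-chlorophenyl]-2-[4-(benzyloxy)phenyl]-4H-chromen-4-one
Product: 12 5-(benzyloxy)-2-{4-(benzyloxy)-3-[5,7-bis(benzyloxy)-2-(4-(benzyloxy)phenyl)-4-oxo-4H-chromen-6-yl]phenyl}-7-methoxy-4H-chromen-4-one, via chromen-2-ylzinc chloride 11 (not isolated)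
Conditions: 4 (1.5 equiv), TMPZnCl·LiCl (2,2,6,6-tetramethylpiperidin-1-ylzinc chloride–LiCl, 1.1 equiv per 4), THF, −30 °C to rt; then 10, Pd(OAc)2 (cat.), XPhos, THF, 60 °C
Reagents that add atoms: none
Why: The hindered zinc amide should remove the C2–H of ring C, the most acidic C–H of 4 because it sits on the vinylic carbon bonded to O1 and β to C4=O, and the covalent C–Zn bond of 11 neither adds to the pyranone nor opens it. Zerovalent palladium ligated by XPhos then inserts into the only C–Cl bond of 10, and transmetalation with 11 followed by reductive elimination forms the C2–C1' bond. The closest known reaction type is the deprotonative C2-zincation of chromones with TMP-zinc bases followed by Negishi coupling with aryl halides to give flavones. No ring is closed and no stereocentre is created. The selectivity needed in 4 is C2 over C3 metalation, and it should be secured by omitting any magnesium or boron Lewis acid on the carbonyl oxygen that would steer the base to C3, so that acidity alone decides. On the other side, 10 carries no O–H to quench 11, its own pyranone C2'' is blocked by ring E and meets no free amide base, and the chloride at C1' (para to O4') is its only carbon–halogen bond.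

**Step 8**
Reactants: 12 5-(benzyloxy)-2-{4-(benzyloxy)-3-[5,7-bis(benzyloxy)-2-(4-(benzyloxy)phenyl)-4-oxo-4H-chromen-6-yl]phenyl}-7-methoxy-4H-chromen-4-one
Product: 13 6-[2-hydroxy-5-(5-hydroxy-7-methoxy-4-oxo-4H-chromen-2-yl)phenyl]-5,7-dihydroxy-2-(4-hydroxyphenyl)-4H-chromen-4-one
Conditions: H2 (1 atm), Pd/C (palladium on carbon), THF–MeOH, rt
Reagents that add atoms: none
Why: Catalytic hydrogenolysis should cleave the five aryl benzyl ethers, while the aryl methyl ether at C7 is inert and the conjugated pyranone double bonds of flavones are not reduced at atmospheric pressure and room temperature.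

**Compound list**
1 | 1-(2,6-dihydroxy-4-methoxyphenyl)ethan-1-one | CC(=O)c1c(O)cc(OC)cc1O | starting material
2 | 1-[2-(benzyloxy)-6-hydroxy-4-methoxyphenyl]ethan-1-one | CC(=O)c1c(O)cc(OC)cc1OCc1ccccc1 | intermediate
3 | (E)-1-[2-(benzyloxy)-6-hydroxy-4-methoxyphenyl]-3-(dimethylamino)prop-2-en-1-one (enaminone, not isolated) | CN(C)/C=C/C(=O)c1c(O)cc(OC)cc1OCc1ccccc1 | intermediate
4 | 5-(benzyloxy)-7-methoxy-4H-chromen-4-one | COc1cc(OCc2ccccc2)c2c(=O)ccoc2c1 | intermediate
5 | apigenin, 5,7-dihydroxy-2-(4-hydroxyphenyl)-4H-chromen-4-one | O=c1cc(-c2ccc(O)cc2)oc2cc(O)cc(O)c12 | starting material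
6 | 7-(benzyloxy)-2-[4-(benzyloxy)phenyl]-5-hydroxy-4H-chromen-4-one | O=c1cc(-c2ccc(OCc3ccccc3)cc2)oc2cc(OCc3ccccc3)cc(O)c12 | intermediate
7 | 7-(benzyloxy)-2-[4-(benzyloxy)phenyl]-5-hydroxy-6-iodo-4H-chromen-4-one | O=c1cc(-c2ccc(OCc3ccccc3)cc2)oc2cc(OCc3ccccc3)c(I)c(O)c12 | intermediate
8 | 5,7-bis(benzyloxy)-2-[4-(benzyloxy)phenyl]-6-iodo-4H-chromen-4-one | O=c1cc(-c2ccc(OCc3ccccc3)cc2)oc2cc(OCc3ccccc3)c(I)c(OCc3ccccc3)c12 | intermediate
9 | [2-(benzyloxy)-5-chlorophenyl]boronic acid | OB(O)c1cc(Cl)ccc1OCc1ccccc1 | starting material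
10 | 5,7-bis(benzyloxy)-6-[2-(benzyloxy)-5-chlorophenyl]-2-[4-(benzyloxy)phenyl]-4H-chromen-4-one | O=c1cc(-c2ccc(OCc3ccccc3)cc2)oc2cc(OCc3ccccc3)c(-c3cc(Cl)ccc3OCc3ccccc3)c(OCc3ccccc3)c12 | intermediate
11 | [5-(benzyloxy)-7-methoxy-4-oxo-4H-chromen-2-yl]zinc chloride, LiCl complex (not isolated) | COc1cc(OCc2ccccc2)c2c(=O)cc([Zn]Cl)oc2c1 | intermediate
12 | 5-(benzyloxy)-2-{4-(benzyloxy)-3-[5,7-bis(benzyloxy)-2-(4-(benzyloxy)phenyl)-4-oxo-4H-chromen-6-yl]phenyl}-7-methoxy-4H-chromen-4-one | COc1cc(OCc7ccccc7)c2c(=O)cc(-c3ccc(OCc7ccccc7)c(-c4c(OCc7ccccc7)cc5oc(-c6ccc(OCc7ccccc7)cc6)cc(=O)c5c4OCc7ccccc7)c3)oc2c1 | intermediate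
13 | 6-[2-hydroxy-5-(5-hydroxy-7-methoxy-4-oxo-4H-chromen-2-yl)phenyl]-5,7-dihydroxy-2-(4-hydroxyphenyl)-4H-chromen-4-one | COc1cc(O)c2c(=O)cc(-c3ccc(O)c(-c4c(O)cc5oc(-c6ccc(O)cc6)cc(=O)c5c4O)c3)oc2c1 | target

**Step count**
Total: 8 steps. Longest linear sequence: 6 steps (5 to 13, steps 3–8).

**Steps most likely to fail**

Step 7. The zincation may stall on the electron-rich chromone or drift to C3, the metalated pyranone may open, or oxidative addition into the electron-rich C–Cl bond may be too slow, so that protonated chromone is returned. The fallback reverses the polarity of the union and sets out from 10. Palladium-catalysed borylation of the C–Cl bond with tetrahydroxydiboron (Pd(OAc)2, XPhos, KOAc, EtOH, 80 °C) would give [4-(benzyloxy)-3-{5,7-bis(benzyloxy)-2-[4-(benzyloxy)phenyl]-4-oxo-4H-chromen-6-yl}phenyl]boronic acid F1. Conjugate addition of F1 to chromone 4 under divalent-palladium catalysis (Pd(TFA)2, 2,2'-bipyridine, AcOH–THF–H2O, 60 °C) would give the racemic flavanone 5-(benzyloxy)-2-{4-(benzyloxy)-3-[5,7-bis(benzyloxy)-2-(4-(benzyloxy)phenyl)-4-oxo-4H-chromen-6-yl]phenyl}-7-methoxy-2,3-dihydro-4H-chromen-4-one F2. Dehydrogenation of F2 (I2 cat., DMSO, 120 °C) removes its only stereocentre and comes back to the route at 12.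

Step 6. Transmetalation at a palladium centre flanked by two ortho benzyloxy groups may be slow, so protodeboronation of 9 and hydrodeiodination of 8 could overtake the coupling. The fallback changes the order of events so that the coupling meets a small, hydrogen-bonded ortho substituent, and sets out from 7. Coupling 7 with 9 while the 5''-hydroxyl is still free (Pd(dppf)Cl2, K3PO4, dioxane–H2O, 90 °C) would give 7-(benzyloxy)-6-[2-(benzyloxy)-5-chlorophenyl]-2-[4-(benzyloxy)phenyl]-5-hydroxy-4H-chromen-4-one F3. Benzylation of the chelated hydroxyl of F3 (BnBr, K2CO3, DMF, 70 °C) comes back to the route at 10.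

Step 8. Hydrogenolysis may stop short when partly debenzylated intermediates precipitate or poison the catalyst, and prolonged exposure risks reduction of a pyranone double bond. The fallback replaces reduction by Lewis-acid dealkylation and sets out from 12: BCl3 with pentamethylbenzene as cation scavenger in CH2Cl2 at −78 °C, then a MeOH quench, should cleave all five benzyl ethers and give 13 directly. The 7-methoxy group has no neighbouring chelating carbonyl and should survive at this temperature. This fallback makes no new compound (F0).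

**Further compounds**
F1 | step 7 | [4-(benzyloxy)-3-{5,7-bis(benzyloxy)-2-[4-(benzyloxy)phenyl]-4-oxo-4H-chromen-6-yl}phenyl]boronic acid | O=c1cc(-c2ccc(OCc3ccccc3)cc2)oc2cc(OCc3ccccc3)c(-c3cc(B(O)O)ccc3OCc3ccccc3)c(OCc3ccccc3)c12
F2 | step 7 | 5-(benzyloxy)-2-{4-(benzyloxy)-3-[5,7-bis(benzyloxy)-2-(4-(benzyloxy)phenyl)-4-oxo-4H-chromen-6-yl]phenyl}-7-methoxy-2,3-dihydro-4H-chromen-4-one (racemic at C2) | COc1cc(OCc7ccccc7)c2C(=O)CC(c3ccc(OCc7ccccc7)c(-c4c(OCc7ccccc7)cc5oc(-c6ccc(OCc7ccccc7)cc6)cc(=O)c5c4OCc7ccccc7)c3)Oc2c1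
F3 | step 6 | 7-(benzyloxy)-6-[2-(benzyloxy)-5-chlorophenyl]-2-[4-(benzyloxy)phenyl]-5-hydroxy-4H-chromen-4-one | O=c1cc(-c2ccc(OCc3ccccc3)cc2)oc2cc(OCc3ccccc3)c(-c3cc(Cl)ccc3OCc3ccccc3)c(O)c12
F0 | step 8 | none | none
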